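**Retrosynthetic overview**
1. Target 23 ⇐ silyl ether 22 (O‑desilylation) ⇐ 12 + 21. The C7–C8 bond of the tridecanone chain (sixth and seventh CH2 of the tether, counted from the furan) is made by a Ni‑electrocatalytic doubly decarboxylative C(sp3)–C(sp3) coupling of two N‑hydroxyphthalimide esters.
2. Enabling feature: the unbranched (CH2)10 tether between furan C5 and the C3 ketone. C7 and C8 are plain methylene carbons, each at least four sp3 carbons from the furan ring, the ketone and the C2 stereocentre, so both map onto primary radicals from simple acids. The 2,3,4,5‑tetrasubstituted furan has no ring C–H and is oxidation‑labile, so the decarboxylation is run cathodically, not as an anodic Kolbe coupling.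
3. 21 ⇐ methyl N‑acetyl‑L‑serinate (chiral pool supplies the only stereocentre): O‑TBS, Weinreb amide, hex‑5‑enyl Grignard, RuO4 cleavage, NHPI ester.
4. 12 ⇐ 2,3‑dimethylmaleic anhydride: PrMgCl mono‑addition, NaBH4, DIBAL‑H/H+ aromatisation, Friedel–Crafts acylation with a C7 half‑ester chloride, Wolff–Kishner, NHPI ester.
5. Ring order: the only ring, the furan, is completed in step 3 (anhydride → butenolide → furan) before any chain chemistry.

Key step: step 12

Remark on the chemistry: compounds 3–6 are racemic or diastereomeric at a carbon that becomes sp2 in furan 7, so they are carried as mixtures; methyl N‑acetyl‑L‑serinate and ethyl 7‑chloro‑7‑oxoheptanoate are taken as commercial.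

Step 1
Reactants: 1 2,3-dimethylmaleic anhydride; 2 n-propylmagnesium chloride
Product: 3 5-hydroxy-3,4-dimethyl-5-propylfuran-2(5H)-one (racemic)
Conditions: 2 (1.05 equiv) added to 1, THF, −78 °C; then 1 M HCl, 0 °C
Reagents that add atoms: none
Why: Grignard mono‑addition to a cyclic anhydride, where the ring‑opened magnesium keto‑carboxylate resists a second addition at −78 °C and closes to the γ‑hydroxybutenolide on acidification; the new C5 centre is racemic and is erased on aromatisation.

Step 2
Reactants: 3
Product: 5 3,4-dimethyl-5-propylfuran-2(5H)-one (racemic), via ring-opened hydroxy acid 4 (not isolated)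
Conditions: NaBH4, 1 M aq. NaOH/THF, 0 °C → rt; then 2 M HCl, rt
Reagents that add atoms: none
Why: Borohydride 1,2‑reduction of the ring‑opened 4‑oxo‑enoate (conjugate reduction is blocked by the tetrasubstituted alkene), then acid lactonisation of the (Z)‑hydroxy acid, the standard γ‑hydroxybutenolide → butenolide conversion; the carbinol centre is racemic and inconsequential.

Step 3
Reactants: 5
Product: 7 3,4-dimethyl-2-propylfuran, via lactol 6 (not isolated)
Conditions: DIBAL-H (1.1 equiv), CH2Cl2, −78 °C; then 1 M HCl, 0 °C → rt; handled under argon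
Reagents that add atoms: none
Why: DIBAL‑H half‑reduction of the lactone to the lactol and acid‑catalysed 1,4‑dehydration, the classical butenolide‑to‑furan aromatisation.

Step 4
Reactants: 7 3,4-dimethyl-2-propylfuran; 8 ethyl 7-chloro-7-oxoheptanoate
Product: 9 ethyl 7-(3,4-dimethyl-5-propylfuran-2-yl)-7-oxoheptanoate
Conditions: SnCl4 (1.05 equiv), CH2Cl2, −78 → −30 °C; aq. NaHCO3 quench
Reagents that add atoms: none
Why: Friedel–Crafts acylation at the single free ring position (C5, α to oxygen); low temperature protects the acid‑sensitive trialkylfuran and the 2‑acylfuran product is deactivated.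

Step 5
Reactants: 9
Product: 11 7-(3,4-dimethyl-5-propylfuran-2-yl)heptanoic acid, via hydrazone carboxylate 10 (not isolated)
Conditions: N2H4·H2O, KOH, diethylene glycol, 130 °C then 195 °C (water distilled off); cold dilute HCl to pH 3–4
Reagents that add atoms: potassium hydroxide [K+].[OH-]
Why: Wolff–Kishner reduction (Huang‑Minlon variant) of the 2‑acylfuran through its hydrazone with concurrent saponification of the ethyl ester, under the strongly basic conditions that alkylfurans tolerate best.

Step 6
Reactants: 11
Product: 12 1,3-dioxoisoindolin-2-yl 7-(3,4-dimethyl-5-propylfuran-2-yl)heptanoate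
Conditions: N-hydroxyphthalimide, DIC, DMAP (cat.), CH2Cl2, rt
Reagents that add atoms: N-hydroxyphthalimide O=C1c2ccccc2C(=O)N1O
Why: Carbodiimide (Steglich‑type) esterification to the redox‑active ester under neutral conditions harmless to the furan.

Step 7
Reactants: 13 methyl N-acetyl-L-serinate
Product: 14 methyl N-acetyl-O-(tert-butyldimethylsilyl)-L-serinate
Conditions: TBSCl, imidazole, DMF, 0 °C → rt
Reagents that add atoms: tert-butyldimethylsilyl chloride CC(C)(C)[Si](C)(C)Cl
Why: Standard imidazole‑promoted silylation of the primary alcohol; the (S)‑centre is not touched.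

Step 8
Reactants: 14
Product: 15 (S)-2-acetamido-3-[(tert-butyldimethylsilyl)oxy]-N-methoxy-N-methylpropanamide
Conditions: MeNHOMe·HCl, i-PrMgCl (excess), THF, −20 → −10 °C; aq. NH4Cl
Reagents that add atoms: N,O-dimethylhydroxylamine hydrochloride CNOC.Cl
Why: Weinreb amide formation by aminolysis of the ester with the chloromagnesium amide; prior N–H deprotonation suppresses α‑enolisation and no activated acid (azlactone) is involved, so the (S)‑centre should be retained.

Step 9
Reactants: 15; 16 6-bromohex-1-ene
Product: 18 N-[(2S)-1-[(tert-butyldimethylsilyl)oxy]-3-oxonon-8-en-2-yl]acetamide, via hex-5-enylmagnesium bromide 17 (not isolated)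
Conditions: 16, Mg, THF, ≤ 25 °C; then 15 (Grignard 3.5 equiv), THF, −20 → 0 °C; aq. NH4Cl
Reagents that add atoms: none
Why: Weinreb ketone synthesis, in which the chelated tetrahedral intermediate prevents over‑addition and the N‑magnesiated acetamide shields the α‑stereocentre from enolisation.

Step 10
Reactants: 18
Product: 20 (7S)-7-acetamido-8-[(tert-butyldimethylsilyl)oxy]-6-oxooctanoic acid, via aldehyde 19 (not isolated)
Conditions: RuCl3·xH2O (cat.), NaIO4 (4 equiv), EtOAc/MeCN/H2O, 0 °C → rt; acid–base extraction
Reagents that add atoms: sodium periodate [Na+].[O-]I(=O)(=O)=O; water O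
Why: RuO4‑catalysed oxidative cleavage of the terminal alkene to the one‑carbon‑shorter acid (aldehyde oxidised on in situ), with ketone, acetamide and silyl ether inert and neutral impurities removed by extraction.

Step 11
Reactants: 20
Product: 21 1,3-dioxoisoindolin-2-yl (7S)-7-acetamido-8-[(tert-butyldimethylsilyl)oxy]-6-oxooctanoate
Conditions: N-hydroxyphthalimide, DIC, CH2Cl2, 0 °C → rt
Reagents that add atoms: N-hydroxyphthalimide O=C1c2ccccc2C(=O)N1O
Why: Carbodiimide esterification at the remote carboxyl group without added base, so the α‑acetamido ketone centre is not exposed to epimerising conditions.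

Step 12
Reactants: 12 (3 equiv); 21 (1 equiv)
Product: 22 N-[(2S)-1-[(tert-butyldimethylsilyl)oxy]-13-(3,4-dimethyl-5-propylfuran-2-yl)-3-oxotridecan-2-yl]acetamide
Conditions: NiCl2·6H2O (cat.), 2,2′:6′,2″-terpyridine (cat.), AgNO3 (sub-stoich.), NMP, undivided cell, Mg(+)/RVC(−), constant current, rt
Reagents that add atoms: none
Why: Cathodic, Ni‑mediated single‑electron reduction of both N‑acyloxyphthalimides releases CO2, phthalimide anion and the two primary radicals (furan–(CH2)6• and •(CH2)4C(=O)–), which the terpyridine–nickel catalyst captures in turn to a dialkylnickel(III) species that reductively eliminates the new CH2–CH2 bond, with the Mg anode supplying the electrons and the in situ silver‑plated cathode keeping the potential low. The closest known reaction type is the Ni‑electrocatalytic doubly decarboxylative C(sp3)–C(sp3) cross‑coupling of two alkyl redox‑active esters, established for primary–primary unions of long‑chain acids. No ring is closed and no stereocentre is created; the existing (S)‑centre is five bonds from the radical site and meets no base stronger than magnesium phthalimide. Cross‑ over homo‑coupling is statistical for two primary partners and is secured by a threefold excess of the achiral furan ester 12, whose non‑polar homodimer should separate easily from the polar cross‑product. Chemoselectivity is secured because only the phthalimide esters are reducible at the working potential, the ketone, acetamide N–H and silyl ether are inert, the fully substituted furan offers no ring C–H for radical attack, and the reductive mode spares the electron‑rich furan that an anodic Kolbe coupling would destroy.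

Step 13
Reactants: 22
Product: 23 N-[(2S)-13-(3,4-dimethyl-5-propylfuran-2-yl)-1-hydroxy-3-oxotridecan-2-yl]acetamide
Conditions: HF·pyridine, excess pyridine, THF, 0 °C → rt; pH 7 buffer work-up
Reagents that add atoms: none
Why: Fluoride desilylation of the primary TBS ether under buffered, non‑basic conditions, chosen to avoid retro‑aldol loss of formaldehyde, β‑elimination or epimerisation of the β‑hydroxy‑α‑acetamido ketone and tolerated by the furan.

**Compound list**
1 | 2,3-dimethylmaleic anhydride | CC1=C(C)C(=O)OC1=O | starting material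
2 | n-propylmagnesium chloride | CCC[Mg]Cl | starting material
3 | 5-hydroxy-3,4-dimethyl-5-propylfuran-2(5H)-one (racemic) | CCCC1(O)OC(=O)C(C)=C1C | intermediate
4 | (Z)-4-hydroxy-2,3-dimethylhept-2-enoic acid (racemic; sodium salt in the flask) | CCCC(O)/C(C)=C(C)\C(=O)O | intermediate
5 | 3,4-dimethyl-5-propylfuran-2(5H)-one (racemic) | CCCC1OC(=O)C(C)=C1C | intermediate
6 | 3,4-dimethyl-5-propyl-2,5-dihydrofuran-2-ol (diastereomer mixture) | CCCC1OC(O)C(C)=C1C | intermediate
7 | 3,4-dimethyl-2-propylfuran | CCCc1occ(C)c1C | intermediate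
8 | ethyl 7-chloro-7-oxoheptanoate | CCOC(=O)CCCCCC(=O)Cl | starting material
9 | ethyl 7-(3,4-dimethyl-5-propylfuran-2-yl)-7-oxoheptanoate | CCCc1oc(C(=O)CCCCCC(=O)OCC)c(C)c1C | intermediate
10 | 7-(3,4-dimethyl-5-propylfuran-2-yl)-7-hydrazinylideneheptanoic acid (potassium salt in the flask) | CCCc1oc(C(=NN)CCCCCC(=O)O)c(C)c1C | intermediate
11 | 7-(3,4-dimethyl-5-propylfuran-2-yl)heptanoic acid | CCCc1oc(CCCCCCC(=O)O)c(C)c1C | intermediate
12 | 1,3-dioxoisoindolin-2-yl 7-(3,4-dimethyl-5-propylfuran-2-yl)heptanoate | CCCc1oc(CCCCCCC(=O)ON2C(=O)c3ccccc3C2=O)c(C)c1C | intermediate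
13 | methyl N-acetyl-L-serinate | CC(=O)N[C@@H](CO)C(=O)OC | starting material
14 | methyl N-acetyl-O-(tert-butyldimethylsilyl)-L-serinate | CC(=O)N[C@@H](CO[Si](C)(C)C(C)(C)C)C(=O)OC | intermediate
15 | (S)-2-acetamido-3-[(tert-butyldimethylsilyl)oxy]-N-methoxy-N-methylpropanamide | CC(=O)N[C@@H](CO[Si](C)(C)C(C)(C)C)C(=O)N(C)OC | intermediate
16 | 6-bromohex-1-ene | C=CCCCCBr | starting material
17 | hex-5-en-1-ylmagnesium bromide | C=CCCCC[Mg]Br | intermediate
18 | N-[(2S)-1-[(tert-butyldimethylsilyl)oxy]-3-oxonon-8-en-2-yl]acetamide | C=CCCCCC(=O)[C@H](CO[Si](C)(C)C(C)(C)C)NC(C)=O | intermediate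
19 | N-[(2S)-1-[(tert-butyldimethylsilyl)oxy]-3,8-dioxooctan-2-yl]acetamide | O=CCCCCC(=O)[C@H](CO[Si](C)(C)C(C)(C)C)NC(C)=O | intermediate
20 | (7S)-7-acetamido-8-[(tert-butyldimethylsilyl)oxy]-6-oxooctanoic acid | OC(=O)CCCCC(=O)[C@H](CO[Si](C)(C)C(C)(C)C)NC(C)=O | intermediate
21 | 1,3-dioxoisoindolin-2-yl (7S)-7-acetamido-8-[(tert-butyldimethylsilyl)oxy]-6-oxooctanoate | O=C(CCCCC(=O)[C@H](CO[Si](C)(C)C(C)(C)C)NC(C)=O)ON1C(=O)c2ccccc2C1=O | intermediate
22 | N-[(2S)-1-[(tert-butyldimethylsilyl)oxy]-13-(3,4-dimethyl-5-propylfuran-2-yl)-3-oxotridecan-2-yl]acetamide | CCCc1oc(CCCCCCCCCCC(=O)[C@H](CO[Si](C)(C)C(C)(C)C)NC(C)=O)c(C)c1C | intermediate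
23 | N-[(2S)-13-(3,4-dimethyl-5-propylfuran-2-yl)-1-hydroxy-3-oxotridecan-2-yl]acetamide | CCCc1oc(CCCCCCCCCCC(=O)[C@H](CO)NC(C)=O)c(C)c1C | target

**Route statistics**
Total step count: 13. Longest linear sequence: 8 steps (steps 1–6, 12, 13 from anhydride 1); the serine branch contributes steps 7–11.

**Steps most likely to fail, with fallbacks**

Step 12. Statistical homo‑coupling could consume the limiting chiral ester, and premature reduction or hydrolysis of the redox‑active esters could give acids or protodecarboxylated chains. Configuration at C2 could also erode through intramolecular 1,6‑hydrogen transfer to the primary radical or through enolisation. The fallback makes the ketone–chain bond by polar chemistry; it sets out from furan 7 and Weinreb amide 15 and comes back at 22. Furan 7 is deprotonated with n‑BuLi (THF, 0 °C) to (3,4-dimethyl-5-propylfuran-2-yl)lithium F1, which is alkylated with excess 1,10‑dibromodecane to 2-(10-bromodecyl)-3,4-dimethyl-5-propylfuran F2. Magnesium in THF converts this into [10-(3,4-dimethyl-5-propylfuran-2-yl)decyl]magnesium bromide F3, which is added to 15 (N–H first deprotonated with i‑PrMgCl) in a Weinreb ketone synthesis to give 22; step 13 then follows.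

Step 4. The Lewis acid and the HCl released could open or oligomerise the electron‑rich trialkylfuran before acylation. The fallback installs the chain by formylation and olefination; it sets out from 7 and comes back at 11. Vilsmeier–Haack formylation of 7 (POCl3, DMF, 0 °C → rt) should give 3,4-dimethyl-5-propylfuran-2-carbaldehyde F4. Wittig olefination with the ylide from (5‑carboxypentyl)triphenylphosphonium bromide (NaHMDS, 2 equiv, THF) should give 7-(3,4-dimethyl-5-propylfuran-2-yl)hept-6-enoic acid F5 as an E/Z mixture. Hydrogenation of the side‑chain alkene only (H2, 1 atm, Pd/C, EtOAc, stopped after one equivalent) then delivers acid 11.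

Step 10. RuO4 could over‑oxidise C–H bonds next to nitrogen or oxygen, the silyl ether could be partly lost in the acidic periodate medium, and cyclised material from radical closure during formation of the hexenyl Grignard reagent could be carried along. The fallback reaches the acid by alcohol oxidation instead of alkene cleavage; it sets out from 15 and comes back at 20. Benzyl 5‑bromopentyl ether and Mg give [5-(benzyloxy)pentyl]magnesium bromide F6, which adds to N‑deprotonated 15 to give N-[(2S)-8-(benzyloxy)-1-[(tert-butyldimethylsilyl)oxy]-3-oxooctan-2-yl]acetamide F7. Hydrogenolysis (H2, Pd/C, EtOAc) gives N-[(2S)-1-[(tert-butyldimethylsilyl)oxy]-8-hydroxy-3-oxooctan-2-yl]acetamide F8, and TEMPO (cat.)/PhI(OAc)2 in MeCN/H2O oxidises the primary alcohol to acid 20.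

**Further compounds**
F1 | step 12 | (3,4-dimethyl-5-propylfuran-2-yl)lithium | [Li]c1oc(CCC)c(C)c1C
F2 | step 12 | 2-(10-bromodecyl)-3,4-dimethyl-5-propylfuran | CCCc1oc(CCCCCCCCCCBr)c(C)c1C
F3 | step 12 | [10-(3,4-dimethyl-5-propylfuran-2-yl)decyl]magnesium bromide | CCCc1oc(CCCCCCCCCC[Mg]Br)c(C)c1C
F4 | step 4 | 3,4-dimethyl-5-propylfuran-2-carbaldehyde | CCCc1oc(C=O)c(C)c1C
F5 | step 4 | 7-(3,4-dimethyl-5-propylfuran-2-yl)hept-6-enoic acid (E/Z mixture) | CCCc1oc(C=CCCCCC(=O)O)c(C)c1C
F6 | step 10 | [5-(benzyloxy)pentyl]magnesium bromide | Br[Mg]CCCCCOCc1ccccc1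
F7 | step 10 | N-[(2S)-8-(benzyloxy)-1-[(tert-butyldimethylsilyl)oxy]-3-oxooctan-2-yl]acetamide | CC(=O)N[C@@H](CO[Si](C)(C)C(C)(C)C)C(=O)CCCCCOCc1ccccc1
F8 | step 10 | N-[(2S)-1-[(tert-butyldimethylsilyl)oxy]-8-hydroxy-3-oxooctan-2-yl]acetamide | CC(=O)N[C@@H](CO[Si](C)(C)C(C)(C)C)C(=O)CCCCCO
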